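## Retrosynthetic overview

1. Target catechol ⇐ reduction of the corresponding o-quinone (redox only).
2. o-Quinone C=O ⇐ one ortho C–Br of tetrabromo-p-cresol, by a new I(V) ipso-oxygenative debromination. The two ortho C–Br bonds are equivalent, so there is no regiochemical question.
3. Tetrabromo-p-cresol ⇐ p-cresol + 4 Br2 (exhaustive SEAr).
4. Rings: only the benzene ring, bought with p-cresol; none is formed.
5. Forward order: 1 → 2 → (3, 4 in the flask) → 5 → 6.

Assumption: the target has no stereocentre and no chiral axis (it is achiral), so "single enantiomer" is taken to mean the single constitution shown and no stereocontrol is needed. Reagents are given by name and SMILES in the steps; numbers are used for substrates, intermediates and products.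

## Route

Step 1
Reactants: 1 4-methylphenol (p-cresol)
Product: 2 2,3,5,6-tetrabromo-4-methylphenol
Conditions: Br2 (4.6 equiv), AlBr3 (10 mol %), ClCH2CH2Cl, 0 → 40 °C, dark; aq NaHSO3 quench
Reagents that add atoms: bromine, BrBr
Why: Exhaustive electrophilic aromatic bromination (SEAr), in which OH directs the first two Br ortho and AlBr3-activated Br2 fills the two positions ortho to CH3, while darkness, ≤40 °C and the bisulfite quench (which returns any 4-bromo-dienone to the phenol) protect the benzylic CH3; no stereocentre is formed.

Step 2
Reactants: 2 2,3,5,6-tetrabromo-4-methylphenol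
Product: 5 3,4,6-tribromo-5-methylcyclohexa-3,5-diene-1,2-dione, via aryloxy-λ5-iodane 3 (not isolated), via gem-bromo iodanyloxy dienone 4 (not isolated)
Conditions: IBX (1.3 equiv), AgOCOCF3 (1.1 equiv), 4 Å MS, DMF, 23 → 45 °C, dark, N2; Et2O, filter, short SiO2 plug
Reagents that add atoms: 2-iodoxybenzoic acid (IBX), O=C1OI(=O)(O)c2ccccc12
Why: Proposed new method: λ5-iodane ipso-oxygenative debromination of an ortho-bromophenol, in which ligand exchange of the phenol at I(V) gives aryloxy-λ5-iodane 3, intramolecular [2,3]-type transfer of the I=O oxygen to the ortho carbon (I(V) → I(III)) gives the racemic, transient gem-bromo(iodanyloxy) dienone 4, and 4, having no ortho H to tautomerise, expels bromide (removed as AgBr so it cannot be re-oxidised to Br+) with O–I cleavage to give the second C=O of o-quinone 5; both ortho carbons of Cs-symmetric 2 are equivalent so only one product can form, and the closest known reaction types are IBX ortho-oxygenation of phenols at ortho C–H to o-quinones, SIBX hydroxylative phenol dearomatisation at ortho-alkyl carbons, and oxidative dehalogenation of p-halophenols to p-quinones; no stereocentre remains in 5.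

Step 3
Reactants: 5 3,4,6-tribromo-5-methylcyclohexa-3,5-diene-1,2-dione
Product: 6 3,4,6-tribromo-5-methylbenzene-1,2-diol
Conditions: Na2S2O4 (2.5 equiv), EtOAc/H2O, 23 °C, N2, 15 min; dilute HCl wash
Reagents that add atoms: none
Why: Dithionite reduction of an electron-poor o-quinone to its catechol (quinone → hydroquinone-type 2 e−/2 H+ reduction) is fast at room temperature and does not touch aryl C–Br or CH3; no stereocentre is involved.

## Compound list

1 | 4-methylphenol (p-cresol) | Cc1ccc(O)cc1 | starting material
2 | 2,3,5,6-tetrabromo-4-methylphenol | Cc1c(Br)c(Br)c(O)c(Br)c1Br | intermediate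
3 | 1-(2,3,5,6-tetrabromo-4-methylphenoxy)-1λ5,2-benziodoxole-1,3-dione (aryloxy-λ5-iodane, not isolated) | Cc1c(Br)c(Br)c(OI2(=O)OC(=O)c3ccccc23)c(Br)c1Br | intermediate
4 | 1-[(1,2,4,5-tetrabromo-3-methyl-6-oxocyclohexa-2,4-dien-1-yl)oxy]-1,2-benziodoxol-3(1H)-one (racemic, not isolated) | O=C1C(Br)=C(Br)C(C)=C(Br)C1(Br)OI2OC(=O)c3ccccc23 | intermediate
5 | 3,4,6-tribromo-5-methylcyclohexa-3,5-diene-1,2-dione (3,5,6-tribromo-4-methyl-o-benzoquinone) | CC1=C(Br)C(=O)C(=O)C(Br)=C1Br | intermediate
6 | 3,4,6-tribromo-5-methylbenzene-1,2-diol (3,5,6-tribromo-4-methylcatechol) | Cc1c(Br)c(O)c(O)c(Br)c1Br | target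

## Step count and risk

Total step count: 3. Longest linear sequence: 3 steps (1 → 2 → 5 → 6).

The three steps most likely to fail:

Step 2 (the proposed new step). The perbrominated phenol is electron-poor and may react slowly with IBX. The iodane adduct could instead lose a benzylic proton to give a p-quinone methide. Any bromide that escapes silver could be oxidised to Br+. The fallback uses only known chemistry, sets out from 1 and comes back to the route at 6. p-Cresol 1 is ortho-formylated (MgCl2, Et3N, paraformaldehyde, MeCN, reflux) to 2-hydroxy-5-methylbenzaldehyde F1. Dakin oxidation (30% H2O2, aq NaOH, 0 °C → rt, then HCl) converts this to 4-methylbenzene-1,2-diol F2. Exhaustive electrophilic bromination of its three free ring positions (Br2 3.1 equiv, AcOH, 15 °C → rt, NaHSO3 work-up) gives 6 directly.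

Step 1. Forcing bromination of a p-cresol can leak into the side chain through a 4-bromo-dienone and quinone methide, giving the 4-hydroxybenzyl bromide. It can also stall at the di- or tribromide. The fallback sets out from 1 and comes back at 2. p-Cresol 1 is O-methylated (MeI, K2CO3, acetone, reflux) to 1-methoxy-4-methylbenzene F3, which cannot form a dienone or quinone methide. Perbromination (Br2, Fe powder, dark, 0 → 50 °C) gives 1,2,4,5-tetrabromo-3-methoxy-6-methylbenzene F4. BBr3 (CH2Cl2, −78 °C → rt) cleaves the methyl ether to give 2.

Step 3. The o-quinone 5 may not survive isolation, and the electron-poor catechol can re-oxidise in air during basic or neutral work-up. The fallback sets out from 5 and comes back at 6. Crude 5 is reductively acetylated (Zn dust, Ac2O, NaOAc, rt) to the air-stable, crystallisable 3,4,6-tribromo-5-methyl-1,2-phenylene diacetate F5. After purification, this is deacetylated under acid (HCl, MeOH, 50 °C, N2) to give 6.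

## Further compounds

F1 | step 2 | 2-hydroxy-5-methylbenzaldehyde | Cc1ccc(O)c(C=O)c1
F2 | step 2 | 4-methylbenzene-1,2-diol | Cc1ccc(O)c(O)c1
F3 | step 1 | 1-methoxy-4-methylbenzene | COc1ccc(C)cc1
F4 | step 1 | 1,2,4,5-tetrabromo-3-methoxy-6-methylbenzene | COc1c(Br)c(Br)c(C)c(Br)c1Br
F5 | step 3 | 3,4,6-tribromo-5-methyl-1,2-phenylene diacetate | CC(=O)Oc1c(Br)c(Br)c(C)c(Br)c1OC(C)=O
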